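The numbers come from no measurement; the run is a simulation.

Which flask ends with the most target, and how much target does each hold at the end?

common to all: initiator 13 mol%
- east: substrate 1.5 M; coupling partner 1.10 equiv; time 6.0 h; a closed flask charged with all of it at once and left for 6.0 h
- west: substrate 1.5 M; coupling partner 1.10 equiv (fed, over 6.00 h); time 6.0 h; a stirred flask in which coupling partner is dosed at a steady rate over 6.00 h without added volume, worked up at 6.0 h
- south-east: substrate 1.5 M (fed, over 6.00 h); coupling partner 1.10 equiv; time 6.0 h; a stirred flask in which substrate is dosed at a steady rate over 6.00 h without added volume, worked up at 6.0 h
- south-west: substrate 1.5 M; coupling partner 1.10 equiv; a single well-mixed tank run continuously and read at steady state, 6.0 h in it on average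

- the set-up with the highest amount of target at the outlet or at the end, in percent of the substrate put in ("none" if the first two lie within 2 percentage points) (east / west / south-east / south-west / none)
- amount of target at the outlet or at the end, in percent of the substrate put in, east
- amount of target at the outlet or at the end, in percent of the substrate put in, west
- amount of target at the outlet or at the end, in percent of the substrate put in, south-east
- amount of target at the outlet or at the end, in percent of the substrate put in, south-west

- in percentages every species weighs as the substrate in it: one ended chains B or side product counts as two
- a step written with two of one species runs at k times the square of its concentration and takes two of it each time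
- the stated concentrations are those of everything mixed, before any reaction; amounts are the same in each set-up
- the feed brings no volume worth counting
- run time (east): 6.0 h

    2 first chain carrier → ended chains B (k1 = 3.4 × 10⁸ /M/s)
    coupling partner + first chain carrier → target + second chain carrier (k2 = 4.1 × 10⁵ /M/min)
    substrate + second chain carrier → by-product + first chain carrier (k3 = 3.7 × 10⁵ /M/min)
    2 second chain carrier → ended chains A (k4 = 3.1 × 10⁸ /M/s)
    initiator → 2 initiating radical (k5 = 5.1 × 10⁻⁶ /min)
    substrate + target → side product (k6 = 0.0023 /M/min)
    substrate + initiating radical → capped initiator + first chain carrier (k7 = 97000 /M/s)

I reckoned east by hand and went no further, starting from its chain rate r, the rate at which coupling partner becomes target. I set carrier formation from initiator equal to carrier loss in pairs, and the two propagation steps equal to each other (the steady-state treatment). That gave, for the charge in east: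

r at the start = 0.185 M/h, which held for 6.0 h makes 73.9% of the substrate charge.

In east the initiator lost 0.184% over the run, hardly any, so I looked to the reagents for the slowing. I supposed an end with the chain having used 0.5 of the substrate charge and substrate down to a third of its charge. Coupling partner then stood at 0.545 of its start, and with substrate and coupling partner at those levels I took the chain rate again:

r at the end / r at the start = 0.389, and the mean of the two ends makes 51.3% of the charge into target.

Substrate also consumes target in a second-order step, at k6 times the product of their two concentrations, and I carried a measure of it forward: the half-life τ that target has with substrate held at its charge, ln(2)/(k6·substrate) = 3.35 h, shorter than the run. Target in east sat on average for 3.00 h at a mean 0.667 of the substrate charge: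

half-lives counted = 0.597, share lost = 33.9%, target in east = 33.9%.

The forecast named east, with 34.5% there, 24.4% in west, 25.5% in south-east and 24.6% in south-west, holding that “the batch with everything present from the start runs fastest”.

East gave 34.7%, west 24.6%, south-east 25.4% and south-west 24.5%.

East held 30.5% as side product, which counts two per unit, so the side step took 30.5% of the target made, where I had put 33.9%. In south-west, substrate at 0.704 M stretched τ to 7.14 h, and 6.0 h on average in the tank gives 0.582 side product per target leaving. With 24.5% of target, south-west should then count 28.5% as side product, and it read 28.6%.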